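**Remark.** The target has no stereogenic element, so the structure as drawn is the single species required. The only stereocentre that appears on the way (the carbinol carbon of 15) is formed as a racemate and is removed in step 9. Ring C is numbered C1' (carries the bridging CH2), C2' (carries the CH2CH2 arm to ring D), C4' (OH) and C6' (OMe).

## Retrosynthetic overview

1. Target 18 ⇐ fluoride desilylation of 17 ⇐ ionic deoxygenation and MOM loss from the diarylcarbinol 15.
2. 15 ⇐ one-pot union of three pieces at ring C: the aryne 13 (from chloroarene 11), the ring D phenethyl Grignard 4 (nucleophile) and the ring A-B aldehyde 9 (electrophile).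
3. Feature used: in ring C the two carbon substituents are vicinal, the ethylene arm on C2' (meta to the C6'-OMe) and the bridge carbon on C1' (ortho to the C6'-OMe). This is the pattern left when a nucleophile and then an electrophile add across a 3-methoxybenzyne.
4. 9 ⇐ ortho-lithiation/formylation of bibenzyl 7 ⇐ Kumada coupling of the same Grignard 4 with bromide 6, since rings A and D are the same homovanillyl unit.
5. All four benzene rings are purchased; no ring is formed in the route.

Key step: step 8

## Route

Step 1
Reactants: 1 homovanillyl alcohol [4-(2-hydroxyethyl)-2-methoxyphenol]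
Product: 2 4-(2-bromoethyl)-2-methoxyphenol
Conditions: CBr4, PPh3, CH2Cl2, 0 °C → rt
Reagents that add atoms: carbon tetrabromide BrC(Br)(Br)Br
Why: Appel reaction; the primary alcohol is activated as its alkoxyphosphonium salt and displaced by bromide, while the phenol cannot be substituted and is returned unchanged on work-up.

Step 2
Reactants: 2 4-(2-bromoethyl)-2-methoxyphenol
Product: 3 [4-(2-bromoethyl)-2-methoxyphenoxy]triisopropylsilane
Conditions: TIPSOTf, 2,6-lutidine, CH2Cl2, 0 °C
Reagents that add atoms: triisopropylsilyl triflate CC(C)[Si](OS(=O)(=O)C(F)(F)F)(C(C)C)C(C)C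
Why: Phenol silylation with a silyl triflate and a hindered, non-nucleophilic base should be fast at 0 °C, and it avoids a free phenoxide that could cyclize onto the bromoethyl arm or a nucleophilic base that could be alkylated by it.

Step 3
Reactants: 3 [4-(2-bromoethyl)-2-methoxyphenoxy]triisopropylsilane
Product: 4 2-(3-methoxy-4-triisopropylsilyloxyphenyl)ethylmagnesium bromide (THF solution, titrated, used in steps 5 and 8)
Conditions: Mg turnings, I2 (cat.), THF, rt → 45 °C
Reagents that add atoms: magnesium [Mg]
Why: Grignard formation by magnesium insertion into a primary alkyl bromide; the aryl methyl ether and the bulky aryl silyl ether are inert to the reagent.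

Step 4
Reactants: 5 3-bromo-5-methoxyphenol
Product: 6 1-bromo-3-methoxy-5-(methoxymethoxy)benzene
Conditions: MOMCl, i-Pr2NEt, CH2Cl2, 0 °C → rt
Reagents that add atoms: chloromethyl methyl ether COCCl
Why: O-alkylation of the phenol with an α-chloro ether (MOM protection) installs the group that later directs lithiation and that falls off under the acid of step 9.

Step 5
Reactants: 4 2-(3-methoxy-4-triisopropylsilyloxyphenyl)ethylmagnesium bromide; 6 1-bromo-3-methoxy-5-(methoxymethoxy)benzene
Product: 7 triisopropyl{2-methoxy-4-[2-(3-methoxy-5-(methoxymethoxy)phenyl)ethyl]phenoxy}silane (ring A-B bibenzyl)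
Conditions: PdCl2(dppf) (3 mol %), THF, rt → 50 °C
Reagents that add atoms: none
Why: Kumada-Corriu sp3-sp2 coupling; the wide-bite-angle dppf ligand speeds reductive elimination so that the primary alkyl-palladium intermediate should couple before β-hydride elimination, and ethers, acetal and silyl ether are inert to the Grignard.

Step 6
Reactants: 7 ring A-B bibenzyl
Product: 9 2-methoxy-6-(methoxymethoxy)-4-[2-(3-methoxy-4-triisopropylsilyloxyphenyl)ethyl]benzaldehyde, via aryllithium 8 (not isolated)
Conditions: n-BuLi, THF, 0 °C; DMF, 0 °C → rt; H2O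
Reagents that add atoms: N,N-dimethylformamide CN(C)C=O
Why: Directed ortho-metalation followed by formylation; the ring B carbon between OMe and OMOM is by far the most acidic and best coordinated site, so lithiation there and quench with DMF should give the 2,6-dioxygenated benzaldehyde.

Step 7
Reactants: 10 3-chloro-5-methoxyphenol
Product: 11 (3-chloro-5-methoxyphenoxy)triisopropylsilane
Conditions: TIPSCl, imidazole, DMF, rt
Reagents that add atoms: triisopropylsilyl chloride CC(C)[Si](Cl)(C(C)C)C(C)C
Why: Standard imidazole-mediated phenol silylation; the bulky silyl group protects the C4' oxygen and shields the two ring positions next to it from metalation in step 8.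

Step 8
Reactants: 11 (3-chloro-5-methoxyphenoxy)triisopropylsilane (1.6 equiv); 4 2-(3-methoxy-4-triisopropylsilyloxyphenyl)ethylmagnesium bromide (1.5 equiv); 9 ring A-B aldehyde (1.0 equiv)
Product: 15 protected diarylcarbinol holding all four rings (racemic at the carbinol carbon), via 2-lithio chloroarene 12 (not isolated), via aryne 13 (not isolated), via arylmagnesium bromide 14 (not isolated)
Conditions: s-BuLi (1.55 equiv), THF, −78 °C; 4, −78 °C → rt → 50 °C; 9, 0 °C → rt; H2O
Reagents that add atoms: none
Why: s-BuLi should remove the one proton of 11 that lies between Cl and OMe (acidified by both and reached through OMe coordination, while the bulky OTIPS shields the other two positions), and on warming the metalated chloroarene 12 loses chloride to give aryne 13. The primary alkyl Grignard 4 should add to the aryne carbon remote from OMe, as aryne distortion and inductive/chelating stabilization of the developing carbanion next to oxygen both require, so that the magnesium of 14 sits between OMe and the new phenethyl arm. This arylmagnesium then adds 1,2 to the non-enolizable aldehyde 9, so the C2'-CH2 and C1'-C(bridge) bonds are made in one flask; the closest known reaction type is the carbomagnesiation of 3-alkoxyarynes released from ortho-lithiated haloarenes with electrophilic quench of the resulting aryl-magnesium, as used for hindered biaryls. No ring is closed. The carbinol carbon is formed without control as a racemate and is erased in step 9. Chemoselectivity rests on order and stoichiometry: the aryne is released slowly in the presence of the more nucleophilic alkyl Grignard so that 4 and not 14 captures it, and 11 is kept slightly above 4 so that little alkyl Grignard remains when the limiting aldehyde is added.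

Step 9
Reactants: 15 protected diarylcarbinol
Product: 17 tris-TIPS diarylmethane with free ring B phenol, via MOM-protected diarylmethane 16 (not isolated)
Conditions: Et3SiH (10 equiv), TFA, CH2Cl2, −40 → 0 °C, then rt
Reagents that add atoms: none
Why: Ionic hydrogenation; the doubly benzylic, electron-rich carbinol ionizes in TFA and the cation is reduced by silane hydride, then on warming TFA cleaves the MOM acetal, with excess Et3SiH reducing the methoxymethyl cation to dimethyl ether so that it cannot alkylate the electron-rich rings (aryl TIPS ethers should survive, and any partial loss is harmless because step 10 removes them).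

Step 10
Reactants: 17 tris-TIPS diarylmethane with free ring B phenol
Product: 18 target, 4-[2-(4-hydroxy-3-methoxyphenyl)ethyl]-2-{[4-hydroxy-2-[2-(4-hydroxy-3-methoxyphenyl)ethyl]-6-methoxyphenyl]methyl}-6-methoxy... i.e. the tetraphenolic bis(bibenzyl) of the given SMILES
Conditions: TBAF (3.5 equiv), AcOH (3.5 equiv), THF, 0 °C → rt
Reagents that add atoms: none
Why: Fluoride-induced cleavage of the three aryl silyl ethers (Si-F bond formation); the acetic acid buffer keeps the electron-rich phenols protonated and limits air oxidation.

## Compound list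

1 | homovanillyl alcohol, 4-(2-hydroxyethyl)-2-methoxyphenol | COc1cc(CCO)ccc1O | starting material
2 | 4-(2-bromoethyl)-2-methoxyphenol | COc1cc(CCBr)ccc1O | intermediate
3 | [4-(2-bromoethyl)-2-methoxyphenoxy]triisopropylsilane | COc1cc(CCBr)ccc1O[Si](C(C)C)(C(C)C)C(C)C | intermediate
4 | 2-(3-methoxy-4-triisopropylsilyloxyphenyl)ethylmagnesium bromide | COc1cc(CC[Mg]Br)ccc1O[Si](C(C)C)(C(C)C)C(C)C | intermediate
5 | 3-bromo-5-methoxyphenol | COc1cc(O)cc(Br)c1 | starting material
6 | 1-bromo-3-methoxy-5-(methoxymethoxy)benzene | COCOc1cc(Br)cc(OC)c1 | intermediate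
7 | ring A-B bibenzyl, triisopropyl{2-methoxy-4-[2-(3-methoxy-5-(methoxymethoxy)phenyl)ethyl]phenoxy}silane | COc1cc(CCc2cc(OC)cc(OCOC)c2)ccc1O[Si](C(C)C)(C(C)C)C(C)C | intermediate
8 | aryllithium of 7, lithiated on ring B between OMe and OMOM | COc1cc(CCc2cc(OC)c([Li])c(OCOC)c2)ccc1O[Si](C(C)C)(C(C)C)C(C)C | intermediate (not isolated)
9 | ring A-B aldehyde, 2-methoxy-6-(methoxymethoxy)-4-[2-(3-methoxy-4-triisopropylsilyloxyphenyl)ethyl]benzaldehyde | COc1cc(CCc2cc(OC)c(C=O)c(OCOC)c2)ccc1O[Si](C(C)C)(C(C)C)C(C)C | intermediate
10 | 3-chloro-5-methoxyphenol | COc1cc(O)cc(Cl)c1 | starting material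
11 | (3-chloro-5-methoxyphenoxy)triisopropylsilane (aryne precursor) | COc1cc(Cl)cc(O[Si](C(C)C)(C(C)C)C(C)C)c1 | intermediate
12 | [2-chloro-6-methoxy-4-(triisopropylsilyloxy)phenyl]lithium | COc1cc(O[Si](C(C)C)(C(C)C)C(C)C)cc(Cl)c1[Li] | intermediate (not isolated)
13 | 3-methoxy-5-(triisopropylsilyloxy)benzyne | COC1=CC(O[Si](C(C)C)(C(C)C)C(C)C)=CC#C1 | intermediate (not isolated)
14 | {2-methoxy-6-[2-(3-methoxy-4-triisopropylsilyloxyphenyl)ethyl]-4-(triisopropylsilyloxy)phenyl}magnesium bromide | COc1cc(O[Si](C(C)C)(C(C)C)C(C)C)cc(CCc2ccc(O[Si](C(C)C)(C(C)C)C(C)C)c(OC)c2)c1[Mg]Br | intermediate (not isolated)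
15 | protected diarylcarbinol with all four rings (racemic carbinol; ring B MOM ether, rings A, C, D TIPS ethers) | COc1cc(CCc2cc(OC)c(C(O)c3c(CCc4ccc(O[Si](C(C)C)(C(C)C)C(C)C)c(OC)c4)cc(O[Si](C(C)C)(C(C)C)C(C)C)cc3OC)c(OCOC)c2)ccc1O[Si](C(C)C)(C(C)C)C(C)C | intermediate
16 | MOM-protected tris-TIPS diarylmethane | COc1cc(CCc2cc(OC)c(Cc3c(CCc4ccc(O[Si](C(C)C)(C(C)C)C(C)C)c(OC)c4)cc(O[Si](C(C)C)(C(C)C)C(C)C)cc3OC)c(OCOC)c2)ccc1O[Si](C(C)C)(C(C)C)C(C)C | intermediate (not isolated)
17 | tris-TIPS diarylmethane with free ring B phenol | COc1cc(CCc2cc(O)c(Cc3c(CCc4ccc(O[Si](C(C)C)(C(C)C)C(C)C)c(OC)c4)cc(O[Si](C(C)C)(C(C)C)C(C)C)cc3OC)c(OC)c2)ccc1O[Si](C(C)C)(C(C)C)C(C)C | intermediate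
18 | target CNP0079000.0 (achiral) | COc1cc(CCc2cc(O)c(Cc3c(CCc4ccc(O)c(OC)c4)cc(O)cc3OC)c(OC)c2)ccc1O | target

## Summary

Total step count: 10. Longest linear sequence: 8 steps (1, 2, 3, 5, 6, 8, 9, 10).

Steps most likely to fail:

1. **Step 8.** The primary alkyl Grignard may be consumed unproductively by the aryne (β-hydride transfer, repeated aryne insertion). The crowded arylmagnesium may also add too slowly to the di-ortho-substituted aldehyde, so that leftover alkyl Grignard takes the aldehyde. Fallback without an aryne, setting out from 11, 9 and 4: 11 is lithiated as before (s-BuLi, THF, −78 °C) and the cold aryllithium 12 is quenched with 9 at −78 °C, before any chloride is lost, to give the chloro carbinol F1. Et3SiH/TFA under the conditions of step 9 should give the chloro diarylmethane phenol F2; no ring D arm is present at this stage, so the cyclization risk of step 9 is absent. Negishi coupling of F2 with the alkylzinc chloride F3 (made from 4 and ZnCl2; Pd(OAc)2/SPhos, THF, rt → 50 °C, excess zinc reagent to cover the free phenol) installs the ring D arm and comes back to the route at 17.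

2. **Step 9.** The benzhydryl cation carries the ring D phenethyl arm on the neighbouring carbon, so intramolecular Friedel-Crafts capture by ring D (seven-membered ring closure) may compete with hydride delivery. Fallback by a radical path, setting out from 15: the alkoxide (NaH, THF, 0 °C) is trapped with CS2 and MeI to give the S-methyl xanthate F4. Barton-McCombie reduction (Bu3SnH, AIBN, toluene, 90 °C) gives the benzhydryl radical, which cannot be captured by the arene in the way the cation can, and hence 16, here isolated. The route is rejoined at 16, which is taken through the acid stage of step 9 (TFA, Et3SiH as scavenger, CH2Cl2, rt) to 17.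

3. **Step 5.** β-Hydride elimination from the phenethyl-palladium intermediate (styrene and reduced arene) and homocoupling of the Grignard may erode the sp3-sp2 coupling. Fallback without a preformed organometallic, setting out from 3 and 6: nickel-catalysed reductive cross-electrophile coupling of the alkyl bromide 3 with the aryl bromide 6 (NiI2, 4,4'-di-tert-butyl-2,2'-bipyridine, Zn dust, NaI, DMA, 60 °C) should give 7 directly, where the route is rejoined. No compound outside the list is made (entry F0).

## Further compounds

F1 | step 8 | chloro carbinol, (2-chloro-6-methoxy-4-triisopropylsilyloxyphenyl)(ring A-B aryl)methanol, racemic | COc1cc(CCc2cc(OC)c(C(O)c3c(Cl)cc(O[Si](C(C)C)(C(C)C)C(C)C)cc3OC)c(OCOC)c2)ccc1O[Si](C(C)C)(C(C)C)C(C)C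
F2 | step 8 | chloro diarylmethane phenol (ring B phenol free, Cl at C2' of ring C) | COc1cc(CCc2cc(O)c(Cc3c(Cl)cc(O[Si](C(C)C)(C(C)C)C(C)C)cc3OC)c(OC)c2)ccc1O[Si](C(C)C)(C(C)C)C(C)C
F3 | step 8 | 2-(3-methoxy-4-triisopropylsilyloxyphenyl)ethylzinc chloride | COc1cc(CC[Zn]Cl)ccc1O[Si](C(C)C)(C(C)C)C(C)C
F4 | step 9 | S-methyl xanthate of carbinol 15 | COc1cc(CCc2cc(OC)c(C(OC(=S)SC)c3c(CCc4ccc(O[Si](C(C)C)(C(C)C)C(C)C)c(OC)c4)cc(O[Si](C(C)C)(C(C)C)C(C)C)cc3OC)c(OCOC)c2)ccc1O[Si](C(C)C)(C(C)C)C(C)C
F0 | step 5 | none | none
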